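**Retrosynthetic overview**
- The target comes from an 8α-hydroxy macrocycle by inverting esterification at C-8 with tiglic acid.
- Key disconnection C-7–C-8: one SmI2 ketyl radical addition–elimination onto a 3-(methoxymethyl)butenolide closes the ten-membered ring and creates the 11(13)-methylene.
- The seco-enal comes from a C-2–C-3 boron aldol followed by Evans–Tishchenko reduction (sets C-3, then C-1, and places the acetate on O-3).
- The pieces are a keto acetal from 2,3-dimethylfuran and a Z-enal butenolide from acrolein, propyne, 2-(methoxymethyl)acrylic acid and CO.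
- Ring order: γ-lactone first (ring-closing metathesis), ten-membered carbocycle second (radical cyclisation).

Assumption: 2-(methoxymethyl)prop-2-enoic acid is bought as a catalogue compound; positions are cited with germacrane numbering (C-1 to C-13), β being the face of H-6 and α the face of H-7.

Step 1
Reactants: 1 acrolein; 2 propyne
Product: 4 (3S)-hex-1-en-4-yn-3-ol, via methyl(prop-1-ynyl)zinc 3 (not isolated)
Conditions: Me2Zn (3 equiv), ProPhenol ligand (10 mol%, the antipode that gives Re-face delivery), Ph3P=O (20 mol%), toluene, 0 °C; then 1, 4 °C, 24 h; aq. NH4Cl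
Reagents that add atoms: none
Why: Trost ProPhenol (dinuclear zinc) asymmetric alkynylation, which works well for enals; delivery of the propynyl group to the Re face of acrolein sets the 3S carbinol that becomes C-6.

Step 2
Reactants: 4 (3S)-hex-1-en-4-yn-3-ol
Product: 6 (3S,4Z)-5-iodohexa-1,4-dien-3-ol, via cyclic vinylalanate 5 (not isolated)
Conditions: NaAlH2(OCH2CH2OMe)2 (1.6 equiv), THF, 0 °C → rt; then I2 (2 equiv), −78 °C; aq. Na2S2O3
Reagents that add atoms: iodine, II
Why: hydroxyl-directed trans-hydroalumination then iodinolysis; aluminium is delivered to the distal alkyne carbon inside an O–Al–C chelate, so iodine ends up cis to the carbinol (Z), the geometry needed for C-4/C-5, and C-6 is untouched.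

Step 3
Reactants: 6 (3S,4Z)-5-iodohexa-1,4-dien-3-ol; 7 2-(methoxymethyl)prop-2-enoic acid
Product: 8 (3S,4Z)-5-iodohexa-1,4-dien-3-yl 2-(methoxymethyl)prop-2-enoate
Conditions: DCC, DMAP (5 mol%), CH2Cl2, 0 °C → rt
Reagents that add atoms: none
Why: Steglich esterification of a secondary bis-allylic alcohol under neutral conditions; no stereocentre is touched.

Step 4
Reactants: 8 (3S,4Z)-5-iodohexa-1,4-dien-3-yl 2-(methoxymethyl)prop-2-enoate
Product: 9 (5S)-5-[(1Z)-2-iodoprop-1-en-1-yl]-3-(methoxymethyl)furan-2(5H)-one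
Conditions: second-generation Grubbs catalyst RuCl2(=CHPh)(PCy3)(H2IMes) (5 mol%), CH2Cl2 (0.01 M), 40 °C
Reagents that add atoms: none
Why: ring-closing metathesis of the vinyl group onto the 1,1-disubstituted acrylate closes the butenolide with loss of ethene, the trisubstituted vinyl iodide being too hindered to take part.

Step 5
Reactants: 9 (5S)-5-[(1Z)-2-iodoprop-1-en-1-yl]-3-(methoxymethyl)furan-2(5H)-one
Product: 10 (2Z)-3-[(2R)-4-(methoxymethyl)-5-oxo-2,5-dihydrofuran-2-yl]-2-methylprop-2-enal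
Conditions: Pd(PPh3)4 (5 mol%), CO (3 atm), Bu3SnH (1.1 equiv, added over 3 h), THF, 50 °C
Reagents that add atoms: carbon monoxide, [C-]#[O+]
Why: Stille carbonylative formylation (oxidative addition, CO insertion, tin hydride capture of the acylpalladium) keeps the Z geometry under neutral conditions that spare the butenolide; 10 is used at once because Z-enals isomerise easily.

Step 6
Reactants: 11 2,3-dimethylfuran
Product: 13 (2E)-3-methyl-4-oxopent-2-enal, via (2Z)-3-methyl-4-oxopent-2-enal 12 (not isolated)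
Conditions: NBS, NaHCO3, acetone/H2O (10:1), −15 °C; then pyridine, rt
Reagents that add atoms: water, O
Why: oxidative furan ring opening (Kobayashi NBS protocol) gives the cis-enedione, which pyridine isomerises by reversible conjugate addition to the E isomer, the C-9/C-10 geometry of the target.

Step 7
Reactants: 13 (2E)-3-methyl-4-oxopent-2-enal
Product: 14 (3E)-5,5-dimethoxy-3-methylpent-3-en-2-one
Conditions: HC(OMe)3 (1.2 equiv), PPTS (2 mol%), MeOH, 0 °C
Reagents that add atoms: trimethyl orthoformate, COC(OC)OC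
Why: chemoselective acetalisation, the aldehyde reacting far faster than the conjugated ketone; this masks C-8 for the aldol.

Step 8
Reactants: 14 (3E)-5,5-dimethoxy-3-methylpent-3-en-2-one; 10 (2Z)-3-[(2R)-4-(methoxymethyl)-5-oxo-2,5-dihydrofuran-2-yl]-2-methylprop-2-enal
Product: 17 (2E,6S,7Z)-6-hydroxy-1,1-dimethoxy-3,7-dimethyl-8-[(2R)-4-(methoxymethyl)-5-oxo-2,5-dihydrofuran-2-yl]octa-2,7-dien-4-one, via boron enolate 15 (not isolated), via boron aldolate 16 (not isolated)
Conditions: (+)-Ipc2BCl (1.3 equiv), Et3N (1.5 equiv), Et2O, −78 → 0 °C; then 10, −78 → −20 °C; then MeOH, pH 7 buffer, H2O2, 0 °C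
Reagents that add atoms: none
Why: Paterson boron aldol of a methyl ketone; the (+)-Ipc ligands direct the enolate to the Si face of the aldehyde and set 3S by reagent control, and low temperature without free base protects the Z-enal and the acidic C-6 hydrogen.

Step 9
Reactants: 17 (2E,6S,7Z)-6-hydroxy-1,1-dimethoxy-3,7-dimethyl-8-[(2R)-4-(methoxymethyl)-5-oxo-2,5-dihydrofuran-2-yl]octa-2,7-dien-4-one
Product: 19 (2E,4S,6S,7Z)-4-hydroxy-3,7-dimethyl-8-[(2R)-4-(methoxymethyl)-5-oxo-2,5-dihydrofuran-2-yl]-1-oxoocta-2,7-dien-6-yl acetate, via acetate dimethyl acetal 18 (not isolated)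
Conditions: SmI2 (0.3 equiv), MeCHO (8 equiv), THF, −10 °C; then 1 M aq. HCl, 0 °C, 20 min
Reagents that add atoms: acetaldehyde, CC=O; water, O
Why: Evans–Tishchenko reduction; the C-3 hemiacetal of acetaldehyde, held on trivalent samarium, delivers hydride intramolecularly to the C-1 ketone, giving the 1,3-anti diol (1S from 3S) with the acetate on O-3 and O-1 free, and dilute acid then unmasks the C-8 aldehyde.

Step 10
Reactants: 19 (2E,4S,6S,7Z)-4-hydroxy-3,7-dimethyl-8-[(2R)-4-(methoxymethyl)-5-oxo-2,5-dihydrofuran-2-yl]-1-oxoocta-2,7-dien-6-yl acetate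
Product: 20 (2E,4S,6S,7Z)-3,7-dimethyl-8-[(2R)-4-(methoxymethyl)-5-oxo-2,5-dihydrofuran-2-yl]-1-oxo-4-(triethylsilyloxy)octa-2,7-dien-6-yl acetate
Conditions: Et3SiCl, imidazole, CH2Cl2, 0 °C
Reagents that add atoms: chlorotriethylsilane, CC[Si](Cl)(CC)CC
Why: silylation of the only free hydroxyl, so that the later C-8 esterification cannot touch O-1 and the radical step has no internal proton source.

Step 11
Reactants: 20 (2E,4S,6S,7Z)-3,7-dimethyl-8-[(2R)-4-(methoxymethyl)-5-oxo-2,5-dihydrofuran-2-yl]-1-oxo-4-(triethylsilyloxy)octa-2,7-dien-6-yl acetate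
Product: 21 3β-acetoxy-8α-hydroxy-1α-(triethylsilyloxy)germacra-4Z,9E,11(13)-trien-12,6α-olide
Conditions: SmI2 (2.5 equiv, 0.1 M in THF, added over 2 h), THF (0.002 M in 20), −40 → 0 °C, no protic additive; aq. NH4Cl
Reagents that add atoms: none
Why: Proposed new method: SmI2 reduces the enal to a samarium ketyl whose carbinol carbon C-8 (the other spin-bearing carbon, C-10, is fully substituted) adds as a radical to C-7 of the butenolide, a second electron gives the samarium enolate, and this expels methoxide (E1cB) to form the C-11 methylene, so ring and α-methylene lactone arise together; addition anti to the C-5 arm gives the trans lactone (H-7α), and the bulky samarium alkoxide takes the outer position with H-8 over the lactone, giving 8α-OH; the closest known chemistry is the Fukuzawa SmI2 ketyl–acrylate coupling, Molander-type medium-ring ketyl–olefin cyclisations and radical addition–elimination on 2-(alkoxymethyl)acrylates.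

Step 12
Reactants: 21 3β-acetoxy-8α-hydroxy-1α-(triethylsilyloxy)germacra-4Z,9E,11(13)-trien-12,6α-olide; 22 tiglic acid
Product: 24 3β-acetoxy-1α-hydroxy-8β-[(2E)-2-methylbut-2-enoyloxy]germacra-4Z,9E,11(13)-trien-12,6α-olide, via silyl-protected tiglate 23 (not isolated)
Conditions: PPh3 (3 equiv), DIAD (3 equiv), toluene, 0 °C (betaine preformed), then 21 and 22, 0 °C → rt; then HF·pyridine, THF, 0 °C
Reagents that add atoms: none
Why: Mitsunobu esterification inverts C-8 (SN2 of tiglate on the oxyphosphonium salt), turning 8α-OH into the 8β tiglate without E/Z loss in the acid, and fluoride then removes the triethylsilyl group without touching the esters.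

**Compound list**
1 | acrolein (prop-2-enal) | C=CC=O | starting material
2 | propyne | CC#C | starting material
3 | methyl(prop-1-ynyl)zinc | C[Zn]C#CC | intermediate
4 | (3S)-hex-1-en-4-yn-3-ol | O[C@@H](C=C)C#CC | intermediate
5 | sodium salt of the cyclic vinylalanate (five-membered O–Al–C ring, Al bearing two 2-methoxyethoxy groups, from trans-hydroalumination of 4) | CC1=C[C@H](C=C)O[Al-]1(OCCOC)OCCOC.[Na+] | intermediate
6 | (3S,4Z)-5-iodohexa-1,4-dien-3-ol | O[C@@H](C=C)/C=C(\I)C | intermediate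
7 | 2-(methoxymethyl)prop-2-enoic acid | C=C(COC)C(=O)O | starting material
8 | (3S,4Z)-5-iodohexa-1,4-dien-3-yl 2-(methoxymethyl)prop-2-enoate | C=C(COC)C(=O)O[C@@H](C=C)/C=C(\I)C | intermediate
9 | (5S)-5-[(1Z)-2-iodoprop-1-en-1-yl]-3-(methoxymethyl)furan-2(5H)-one | COCC1=C[C@@H](/C=C(\I)C)OC1=O | intermediate
10 | (2Z)-3-[(2R)-4-(methoxymethyl)-5-oxo-2,5-dihydrofuran-2-yl]-2-methylprop-2-enal | COCC1=C[C@@H](/C=C(/C)C=O)OC1=O | intermediate
11 | 2,3-dimethylfuran | Cc1occc1C | starting material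
12 | (2Z)-3-methyl-4-oxopent-2-enal | CC(=O)/C(C)=C\C=O | intermediate
13 | (2E)-3-methyl-4-oxopent-2-enal | CC(=O)/C(C)=C/C=O | intermediate
14 | (3E)-5,5-dimethoxy-3-methylpent-3-en-2-one | CC(=O)/C(C)=C/C(OC)OC | intermediate
15 | (3E)-2-[(+)-diisopinocampheylboryloxy]-5,5-dimethoxy-3-methylpenta-1,3-diene (boron enolate of 14) | C=C(OB([C@H]1C[C@H]2C[C@@H]([C@@H]1C)C2(C)C)[C@H]1C[C@H]2C[C@@H]([C@@H]1C)C2(C)C)/C(C)=C/C(OC)OC | intermediate
16 | O-(diisopinocampheylboryl) aldolate of 17 (boron on O-3) | COCC1=C[C@@H](/C=C(/C)[C@@H](OB([C@H]2C[C@H]3C[C@@H]([C@@H]2C)C3(C)C)[C@H]2C[C@H]3C[C@@H]([C@@H]2C)C3(C)C)CC(=O)/C(C)=C/C(OC)OC)OC1=O | intermediate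
17 | (2E,6S,7Z)-6-hydroxy-1,1-dimethoxy-3,7-dimethyl-8-[(2R)-4-(methoxymethyl)-5-oxo-2,5-dihydrofuran-2-yl]octa-2,7-dien-4-one | COCC1=C[C@@H](/C=C(/C)[C@@H](O)CC(=O)/C(C)=C/C(OC)OC)OC1=O | intermediate
18 | (2E,4S,6S,7Z)-4-hydroxy-1,1-dimethoxy-3,7-dimethyl-8-[(2R)-4-(methoxymethyl)-5-oxo-2,5-dihydrofuran-2-yl]octa-2,7-dien-6-yl acetate | COCC1=C[C@@H](/C=C(/C)[C@@H](OC(C)=O)C[C@H](O)/C(C)=C/C(OC)OC)OC1=O | intermediate
19 | (2E,4S,6S,7Z)-4-hydroxy-3,7-dimethyl-8-[(2R)-4-(methoxymethyl)-5-oxo-2,5-dihydrofuran-2-yl]-1-oxoocta-2,7-dien-6-yl acetate | COCC1=C[C@@H](/C=C(/C)[C@@H](OC(C)=O)C[C@H](O)/C(C)=C/C=O)OC1=O | intermediate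
20 | (2E,4S,6S,7Z)-3,7-dimethyl-8-[(2R)-4-(methoxymethyl)-5-oxo-2,5-dihydrofuran-2-yl]-1-oxo-4-(triethylsilyloxy)octa-2,7-dien-6-yl acetate | COCC1=C[C@@H](/C=C(/C)[C@@H](OC(C)=O)C[C@H](O[Si](CC)(CC)CC)/C(C)=C/C=O)OC1=O | intermediate
21 | 3β-acetoxy-8α-hydroxy-1α-(triethylsilyloxy)germacra-4Z,9E,11(13)-trien-12,6α-olide (H-6β, H-7α) | C=C1C(=O)O[C@@H]2/C=C(/C)[C@@H](OC(C)=O)C[C@H](O[Si](CC)(CC)CC)/C(C)=C/[C@H](O)[C@@H]12 | intermediate
22 | tiglic acid, (2E)-2-methylbut-2-enoic acid | C/C=C(\C)C(=O)O | starting material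
23 | 3β-acetoxy-8β-[(2E)-2-methylbut-2-enoyloxy]-1α-(triethylsilyloxy)germacra-4Z,9E,11(13)-trien-12,6α-olide | C=C1C(=O)O[C@@H]2/C=C(/C)[C@@H](OC(C)=O)C[C@H](O[Si](CC)(CC)CC)/C(C)=C/[C@@H](OC(=O)/C(C)=C/C)[C@@H]12 | intermediate
24 | 3β-acetoxy-1α-hydroxy-8β-[(2E)-2-methylbut-2-enoyloxy]germacra-4Z,9E,11(13)-trien-12,6α-olide (CNP0319825.6) | C=C1C(=O)O[C@@H]2/C=C(/C)[C@@H](OC(C)=O)C[C@H](O)/C(C)=C/[C@@H](OC(=O)/C(C)=C/C)[C@@H]12 | target

**Step count and risks**
Total step count: 12. Longest linear sequence: 10 (steps 1–5, then 8–12).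

Most at risk is step 11. The ten-membered ketyl–olefin closure may lose to simple reduction or pinacol coupling, and the ring-fusion and C-8 selectivity are predictions. The fallback abandons the ketyl radical for an allylmetal addition across the same bond. It sets out from 20: Me2BBr (CH2Cl2, −78 °C) turns the allylic methyl ether into (2E,4S,6S,7Z)-8-[(2R)-4-(bromomethyl)-5-oxo-2,5-dihydrofuran-2-yl]-3,7-dimethyl-1-oxo-4-(triethylsilyloxy)octa-2,7-dien-6-yl acetate F1. CrCl2 (6 equiv, divalent chromium) in THF/DMF at 0.002 M then closes C-7–C-8 by an intramolecular Nozaki–Hiyama allylation through the γ-carbon of the allylchromium. The chair-like transition state with the C-6 substituent trans to the CH2Cr group is anti-selective, which is again the trans lactone with 8α-OH, so the fallback comes back to the route at 21.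

Second is step 12. Mitsunobu inversion at a hindered allylic carbinol next to a Michael-accepting lactone may give elimination or phosphine adducts. The fallback replaces SN2 inversion by oxidation and reduction, and sets out from 21. Dess–Martin periodinane (CH2Cl2, NaHCO3, 0 °C) gives 3β-acetoxy-8-oxo-1α-(triethylsilyloxy)germacra-4Z,9E,11(13)-trien-12,6α-olide F2. NaBH4/CeCl3 (MeOH, −78 °C) delivers hydride to the α face, anti to the β-oriented C-7–C-11 bond, giving 3β-acetoxy-8β-hydroxy-1α-(triethylsilyloxy)germacra-4Z,9E,11(13)-trien-12,6α-olide F3. Yamaguchi esterification with 22 (2,4,6-trichlorobenzoyl chloride, Et3N, DMAP, toluene) proceeds with retention and comes back to the route at 23, which is desilylated as in step 12.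

Third is step 8. Traces of amine can isomerise the Z-enal or epimerise C-6 of 10, and the enantioselectivity of methyl ketone boron aldols is moderate. The fallback is a base-free Lewis-acid aldol and sets out from 14. LDA/Me3SiCl (THF, −78 °C) gives (3E)-5,5-dimethoxy-3-methyl-2-(trimethylsilyloxy)penta-1,3-diene F4. A Mukaiyama aldol with 10 under Yamamoto's tartrate-derived acyloxyborane catalyst (EtCN, −78 °C) gives the trimethylsilyl ether of 17 F5. Citric acid in MeOH removes the silyl group while keeping the acetal, and the fallback comes back to the route at 17.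

**Further compounds**
F1 | step 11 | (2E,4S,6S,7Z)-8-[(2R)-4-(bromomethyl)-5-oxo-2,5-dihydrofuran-2-yl]-3,7-dimethyl-1-oxo-4-(triethylsilyloxy)octa-2,7-dien-6-yl acetate | BrCC1=C[C@@H](/C=C(/C)[C@@H](OC(C)=O)C[C@H](O[Si](CC)(CC)CC)/C(C)=C/C=O)OC1=O
F2 | step 12 | 3β-acetoxy-8-oxo-1α-(triethylsilyloxy)germacra-4Z,9E,11(13)-trien-12,6α-olide | C=C1C(=O)O[C@@H]2/C=C(/C)[C@@H](OC(C)=O)C[C@H](O[Si](CC)(CC)CC)/C(C)=C/C(=O)[C@@H]12
F3 | step 12 | 3β-acetoxy-8β-hydroxy-1α-(triethylsilyloxy)germacra-4Z,9E,11(13)-trien-12,6α-olide | C=C1C(=O)O[C@@H]2/C=C(/C)[C@@H](OC(C)=O)C[C@H](O[Si](CC)(CC)CC)/C(C)=C/[C@@H](O)[C@@H]12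
F4 | step 8 | (3E)-5,5-dimethoxy-3-methyl-2-(trimethylsilyloxy)penta-1,3-diene | C=C(O[Si](C)(C)C)/C(C)=C/C(OC)OC
F5 | step 8 | trimethylsilyl ether of 17 (silyl on O-3) | COCC1=C[C@@H](/C=C(/C)[C@@H](O[Si](C)(C)C)CC(=O)/C(C)=C/C(OC)OC)OC1=O
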